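The easy step comes first. In the blue run the substrate reads 0% at 0.833 h, and the target reads 31.9% then and 32.0% at 8.00 h. So I take that plateau as the end in delta and eta at 12 h, and the question becomes how the substrate divides between its products.

all flasks: substrate 47 mM
- blue: first nucleophile 47 mM; second nucleophile 74 mM; run made earlier
- teal: first nucleophile 47 mM; second nucleophile 98 mM; run made earlier
- red: first nucleophile 47 mM; second nucleophile 130 mM; run made earlier
- delta: first nucleophile 47.0 mM; second nucleophile 140 mM; time 12 h
- eta: first nucleophile 47.0 mM; second nucleophile 70.0 mM; time 12 h

| run | time / h | target / % | other capture product / % | solvolysis product / % | substrate / % |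
|---|---|---|---|---|---|
| blue | 0.833 | 31.9 | 65.5 | 2.4 | 0 |
| blue | 2.00 | 32.2 | 65.3 | 1.4 | 0 |
| blue | 4.00 | 31.7 | 66.6 | 3.1 | 0.3 |
| blue | 6.00 | 32.3 | 65.9 | 2.1 | 0.3 |
| blue | 8.00 | 32.0 | 65.9 | 2.7 | 0 |
| teal | 0.833 | 26.5 | 71.4 | 1.8 | 0 |
| teal | 2.00 | 27.2 | 71.9 | 2.1 | 0 |
| teal | 4.00 | 26.0 | 70.7 | 1.4 | 0 |
| teal | 6.00 | 26.1 | 71.6 | 1.0 | 0.2 |
| teal | 8.00 | 26.3 | 71.6 | 1.9 | 0.1 |
| red | 0.667 | 22.6 | 76.0 | 2.1 | 0.3 |
| red | 1.33 | 22.5 | 76.0 | 1.8 | 0.2 |
| red | 2.50 | 22.3 | 75.6 | 1.4 | 0 |
| red | 4.00 | 22.3 | 76.9 | 0.9 | 0.1 |
| red | 8.00 | 22.2 | 75.4 | 1.0 | 0.9 |

(each reading ± 0.5 percentage points)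



* which of these there is most of at the end, counted by the substrate in it, delta (other capture product / solvolysis product / substrate / target)
* which of these there is most of at the end, counted by the substrate in it, eta (other capture product / solvolysis product / substrate / target)
* the largest of these amounts at the end, in percent of the substrate charged, delta
* the largest of these amounts at the end, in percent of the substrate charged, eta

Can the plain ratio be carried across? Other capture product over target climbs from 2.06 in blue to 3.40 in red, while both nucleophiles are being consumed, so I divide one rate by the other. Suppose the substrate gives a short-lived intermediate that meets both nucleophiles. Each capture rate then holds [intermediate] times [its nucleophile], so in the quotient the intermediate and the time cancel. Counting capture as the loss of each nucleophile, the fractional loss of second nucleophile in each small step is a constant multiple of the fractional loss of first nucleophile, and fractional losses add up as logarithms.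

Blue's last reading gives 1.41: this is S, my apparent selectivity factor, the logarithm of the fraction of the second nucleophile's charge not taken by capture over the logarithm of the fraction of the first nucleophile's charge not taken by capture. Red reads 1.27, a drift smaller than the plain ratio's. A straight line in [second nucleophile] gives me 1.42 for eta and 1.24 for delta.

Does the forecast fit S? It says other capture product at 77% in delta (76.2% to 78.1%) and other capture product at 64.7% in eta (63.8% to 65.5%): “These look like kinetically fixed, competing captures.” With my S, its eta figure implies 33.1% target, leaving 2.16% for solvolysis product. Its delta figure implies 21.4%, leaving 1.62%. Solvolysis product reads 2.7% in blue and 1.0% in red, so I commit to the same answers.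

The flask gives other capture product at 77.3% in delta and other capture product at 64.5% in eta.

    second nucleophile + intermediate → other capture product (k = 44.0 L mol⁻¹ min⁻¹)
    second nucleophile ⇌ dormant form (K = 0.450, k = 0.0130 min⁻¹)
    intermediate → solvolysis product (k = 0.0640 min⁻¹)
    2 second nucleophile → self-condensation product (k = 0.330 L mol⁻¹ min⁻¹)
    substrate → intermediate (k = 0.280 min⁻¹)
    first nucleophile + intermediate → target (k = 25.0 L mol⁻¹ min⁻¹)

In eta the free second nucleophile still falls from 6.86% of its charge at 6.00 h to 3.90% at 12.0 h, yet the other capture product stands at 64.5% then and at 64.5% after 120 h. S counts capture, not what stands free: in eta capture took 43.3% of the charge of second nucleophile, and 17.8 mM of self-condensation product stands beside it at 12.0 h. Put into S, eta's end gives 1.40 against my 1.42, and delta's end gives 1.25 against my 1.24.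

All runs are calculated with made-up constants; scatter was added.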